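## The problem

Compound 27 is an isoflavan quinone: a chroman (benzo ring A fused to pyran ring C) that carries a 2,3-dimethoxy-1,4-benzoquinone (ring B) on C3 through one C–C bond. Its only stereocentre is C3 (S). Nothing else in the molecule can relay chirality to it, so it must be set by a catalyst or reagent. Once the quinone is present the C3–H bond can enolise toward a quinone methide, so base has to be kept away from the last stages. Ring A bears oxygen on four adjacent carbons (O1 on C8a, a free hydroxyl on C8, methoxyls on C7 and C6), and the C8 oxygen must stay distinguishable from the two methyl ethers. The quinone will not survive organolithiums, hydride, phosphines or amines, and the electron-rich C8 phenol will not survive strong oxidants, so both are best revealed at the very end. The feature that invites a de novo construction of ring A is that C8, C7, C6 and C5 map onto the four carbons of a squarate adduct (carbinol carbon, two methoxy carbons, carbonyl carbon), while C8a=C4a can be the double bond of a cyclic enol ether whose oxygen is O1.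

## Retrosynthesis

**27 to 24.** The quinone of 27 is traced back to hydroquinone 26 and its dibenzyl ether 25, and the C8 hydroxyl of 25 to silyl ether 24 (two O–benzyl bonds and one O–Si bond are cut). Methyl ethers on ring B with a late oxidative demethylation were set aside, because an oxidant strong enough for that would also attack the tetraoxygenated ring A. Benzyl and silyl groups come off under neutral or buffered conditions. The forward sequence needs an oxidant that takes the hydroquinone but not the C8 phenol.

**24 to 22.** The C5–H bond of 24 is traced back to triflate 23 and phenol 22. This adds an oxygen that the target lacks and is the price of the ring A construction below. The C5 hydroxyl of 22 is the only free hydroxyl, so no selectivity question arises, and formate reduction of aryl triflates is dependable.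

**22 to 19 (key disconnection).** The C4a–C5 bond is cut and ring A is unravelled to cyclobutenone 19, whose four ring carbons become C5 to C8. The neighbouring cut, joining the ketene carbon to C8a instead, would give the C8 hydroxyl directly with no surplus oxygen. It would need a β-metallated enol ether and a 4-unsubstituted cyclobutenone, and it would pair the electrophilic ketene carbon with the electrophilic end of the enol ether. The chosen mode pairs the ketene carbon with the nucleophilic β-carbon. The simplification is large: the whole of ring A disappears, and 19 is one C–C bond away from two simple pieces. The forward reaction needs outward rotation of the silyloxy group, clean 6π closure and tautomerisation.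

**19 to 15 and 16.** The C8–C8a bond is cut between the carbinol carbon and the pyranyl group, giving vinyllithium 17 and dimethyl squarate 16. Vinyllithium 17 is generated from stannane 15, because direct deprotonation of the enol ether would need a base that attacks the benzyl ethers. Alkoxide 18 is silylated in the same flask.

**15 to 8.** The C–Sn bond of 15 is traced to sulfone 12, and this to hydroxy enol ether 10, lactol 9 and lactone 8. The only skeletal bond cut is the C=C bond made by a methoxymethylene Wittig reaction, which supplies C8a at the correct oxidation level. A six-membered lactone with the aryl group in the right place cannot be made directly by conjugate addition, so the five-membered lactone is homologated by one carbon.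

**8 to 6 and 7.** The C3–aryl bond is cut: rhodium-catalysed conjugate addition of boronic acid 6 to furanone 7. This sets the only stereocentre early, by a catalyst, on simple achiral components. Later options such as hydrogenation of a chromene are not open, because ring A does not exist until step 10.

**6 to 1.** Boronic acid 6 comes from bromide 4, dibenzyl ether 3 and quinone 1 by borylation, bromination and reductive benzylation. Ring B is thus bought with its oxygen pattern complete and stored as a robust hydroquinone diether.

## Roads not taken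

**Alternative 1:** The C3–aryl bond is cut together with a temporary C4–O bond. Quinone 1 and 8-(benzyloxy)-6,7-dimethoxy-2H-chromene A1 would be joined under a stoichiometric TADDOL complex of TiCl2(OiPr)2 (tetravalent titanium) to give the cis-fused pterocarpan A2. Hydrogenolysis would then open the benzylic C4–O bond and remove the benzyl ether, and oxidation would give 27.
- Merits: it is convergent, ring B arrives as the commercial quinone with every oxygen in place, and only two operations follow the key step. It would be clearly shorter than the fourteen steps planned here and uses no tin.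
- Weak points: the chiral Lewis acid is stoichiometric. The selectivity of this formal cycloaddition, and its competition with cyclobutane formation, depends strongly on the quinone substitution. A 2,3-dimethoxyquinone offers two chelating sites and is a weaker electrophile than the monoalkoxy quinones for which the reaction is best behaved. A1 still needs a ring A with four adjacent, differentiated oxygens made from a polyoxygenated phenol.
- Comparison: the chosen plan offers a catalytic enantioselective step with a predictable sense on a simple acceptor, and a ring A oxygen pattern that comes differentiated from squarate.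

**Alternative 2:** The C3–aryl and C4–C4a bonds are cut in one conjunctive coupling. Vinylboronic ester A3 is treated with aryllithium 5, and aryl bromide A4 is coupled under Pd(OAc)2 and MandyPhos with NaOTf. A palladium-induced 1,2-aryl shift from boron to carbon gives the secondary benzylic boronate A5. One-carbon homologation of the C–B bond, desilylation, ring closure of the pyran by C–O bond formation, hydrogenolysis and oxidation would follow.
- Merits: it is the most convergent of the four plans, it is catalytic in the chiral ligand, and it makes two skeletal bonds and the stereocentre in one step. In these respects it is better than the chosen plan.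
- Weak points: both aryl partners are electron-rich and ortho-substituted. The migrating group carries an ortho benzyloxy group and A4 is flanked by a silyloxy group, which slows oxidative addition and the 1,2-shift and favours direct aryl transfer. The homologation is on a hindered benzylic boronate. A4 is a pentasubstituted arene that again requires selective protection of a polyoxygenated phenol.
- Comparison: the chosen plan offers closer precedent for each step on comparable substrates and builds ring A without any aromatic starting material.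

**Alternative 3:** The quinone ring is cut between the squarate carbons and an alkyne. The lithium acetylide of (3S)-3-ethynyl-6,7-dimethoxy-8-(methoxymethoxy)chroman A6 adds to squarate 16 to give carbinol A7. Heating in toluene opens A7 to an alkynyl ketene that closes to the quinone A8, and removal of the acetal gives 27.
- Merits: the quinone is formed last, under neutral thermal conditions, without an oxidant and without protecting groups on ring B. For ring B this is more economical than the chosen plan, which has to reduce, protect, deprotect and re-oxidise a quinone.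
- Weak points: everything difficult is moved into A6. Ring A must be made conventionally, and the propargylic C3 stereocentre has to be set on the chroman, most simply through an epimerisable α-branched aldehyde. The alkynyl ring expansion goes through a diradical that can partition between the quinone and a five-membered alkylidene cyclopentenedione.
- Comparison: both plans use squarate thermolysis. The chosen plan spends it on ring A, whose oxygen pattern cannot be bought, and buys ring B as quinone 1. It pays for this with a surplus oxygen at C5 and a longer sequence.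

Key step: step 10

Remark: the C3 descriptor is read as S from the target structure. The sense of induction of (S)-BINAP in step 4 is assigned by the model established for cyclic enones and unsaturated lactones and would be confirmed at lactone 8 before going on.

## Route

Step 1
Reactants: 1 2,3-dimethoxy-1,4-benzoquinone
Product: 3 1,4-bis(benzyloxy)-2,3-dimethoxybenzene, via hydroquinone 2 (not isolated)
Conditions: Na2S2O4, THF/H2O, rt; then KOH, BnBr, Bu4NBr (cat.), rt to 40 °C, N2
Reagents that add atoms: benzyl bromide, BrCc1ccccc1
Why: Dithionite reduces the quinone to hydroquinone 2, whose dianion is benzylated twice in the same flask under phase-transfer Williamson conditions (reductive alkylation of a quinone); nitrogen and a slight excess of dithionite keep 2 from re-oxidising before it is capped.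

Step 2
Reactants: 3 1,4-bis(benzyloxy)-2,3-dimethoxybenzene
Product: 4 1,4-bis(benzyloxy)-5-bromo-2,3-dimethoxybenzene
Conditions: NBS (1.0 equiv), MeCN, 0 °C to rt
Reagents that add atoms: N-bromosuccinimide, O=C1CCC(=O)N1Br
Why: Electrophilic aromatic bromination of an electron-rich arene with NBS in a polar solvent; the two free ring positions are equivalent by symmetry and the first bromine deactivates the ring enough for one equivalent to stop at the monobromide.

Step 3
Reactants: 4 1,4-bis(benzyloxy)-5-bromo-2,3-dimethoxybenzene
Product: 6 [2,5-bis(benzyloxy)-3,4-dimethoxyphenyl]boronic acid, via aryllithium 5 (not isolated)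
Conditions: n-BuLi, THF, −78 °C; B(OiPr)3, −78 °C to rt; dilute aq. HCl
Reagents that add atoms: triisopropyl borate, CC(C)OB(OC(C)C)OC(C)C; water, O
Why: Bromine–lithium exchange at −78 °C is faster than deprotonation of the benzylic OCH2 groups; aryllithium 5 is borylated by the borate ester and the boronic acid is released on mildly acidic work-up.

Step 4
Reactants: 6 [2,5-bis(benzyloxy)-3,4-dimethoxyphenyl]boronic acid; 7 furan-2(5H)-one
Product: 8 (4S)-4-[2,5-bis(benzyloxy)-3,4-dimethoxyphenyl]dihydrofuran-2(3H)-one
Conditions: [Rh(OH)((S)-binap)]2 (3 mol % Rh), 7 (3 equiv), dioxane/H2O 10:1, 40 °C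
Reagents that add atoms: none
Why: Hayashi–Miyaura asymmetric 1,4-addition: the aryl group passes from boron to monovalent rhodium, adds across the C=C bond of 7 held in the BINAP pocket, and protonolysis of the rhodium enolate returns the hydroxo complex; the new stereocentre (C3 of the target) is set by the ligand, (S)-BINAP being expected to give the (4S)-lactone; the cheap acceptor is used in excess so that insertion outruns protodeboronation of 6.

Step 5
Reactants: 8 (4S)-4-[2,5-bis(benzyloxy)-3,4-dimethoxyphenyl]dihydrofuran-2(3H)-one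
Product: 9 (4S)-4-[2,5-bis(benzyloxy)-3,4-dimethoxyphenyl]tetrahydrofuran-2-ol (both anomers)
Conditions: iBu2AlH (1.1 equiv), CH2Cl2, −78 °C
Reagents that add atoms: none
Why: Partial reduction of a γ-lactone to the lactol at low temperature, where the tetrahedral aluminate does not collapse; the stereocentre is β to the carbonyl group and cannot epimerise.

Step 6
Reactants: 9 (4S)-4-[2,5-bis(benzyloxy)-3,4-dimethoxyphenyl]tetrahydrofuran-2-ol
Product: 10 (2S)-2-[2,5-bis(benzyloxy)-3,4-dimethoxyphenyl]-5-methoxypent-4-en-1-ol (E and Z)
Conditions: MeOCH2PPh3Cl (3 equiv), KOtBu (3 equiv), THF, 0 °C to rt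
Reagents that add atoms: (methoxymethyl)triphenylphosphonium chloride, COC[P+](c1ccccc1)(c1ccccc1)c1ccccc1.[Cl-]
Why: Wittig olefination of the open hydroxy-aldehyde form of the lactol with the methoxymethylene ylide (the first equivalent is spent on the hydroxyl group) adds the carbon that becomes C8a and leaves it at the aldehyde oxidation level as an enol ether.

Step 7
Reactants: 10 (2S)-2-[2,5-bis(benzyloxy)-3,4-dimethoxyphenyl]-5-methoxypent-4-en-1-ol
Product: 12 (5S)-5-[2,5-bis(benzyloxy)-3,4-dimethoxyphenyl]-2-(phenylsulfonyl)tetrahydro-2H-pyran (both C2 epimers), via methyl acetal 11 (not isolated)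
Conditions: PhSO2H (2 equiv), CaCl2, CH2Cl2, rt
Reagents that add atoms: benzenesulfinic acid, O=S(O)c1ccccc1
Why: The sulfinic acid protonates the enol ether, the oxocarbenium ion is captured by the primary hydroxyl to give six-membered acetal 11, and this ionises again and is trapped at sulfur by benzenesulfinate while CaCl2 binds the methanol (formation of a 2-sulfonyl cyclic ether from a lactol ether); the C2 epimers are of no consequence.

Step 8
Reactants: 12 (5S)-5-[2,5-bis(benzyloxy)-3,4-dimethoxyphenyl]-2-(phenylsulfonyl)tetrahydro-2H-pyran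
Product: 15 tributyl{(3S)-3-[2,5-bis(benzyloxy)-3,4-dimethoxyphenyl]-3,4-dihydro-2H-pyran-6-yl}stannane, via lithiated sulfone 13 (not isolated), via stannyl sulfone 14 (not isolated)
Conditions: n-BuLi, THF, −78 °C; Bu3SnCl, −78 °C to rt; then iPr2NEt, CHCl3, 60 °C
Reagents that add atoms: tributyltin chloride, CCCC[Sn](Cl)(CCCC)CCCC
Why: The proton alpha to both the sulfonyl group and the ring oxygen is removed selectively at −78 °C, carbanion 13 is stannylated, and the geminal stannyl sulfone 14 loses benzenesulfinic acid on warming with the amine base (ionisation assisted by the ring oxygen, then loss of a C3 proton) to give the cyclic alpha-stannyl enol ether; the aryl-bearing centre is two carbons away and unaffected.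

Step 9
Reactants: 15 tributyl{(3S)-3-[2,5-bis(benzyloxy)-3,4-dimethoxyphenyl]-3,4-dihydro-2H-pyran-6-yl}stannane; 16 dimethyl squarate
Product: 19 4-{(3S)-3-[2,5-bis(benzyloxy)-3,4-dimethoxyphenyl]-3,4-dihydro-2H-pyran-6-yl}-4-[(tert-butyldimethylsilyl)oxy]-2,3-dimethoxycyclobut-2-en-1-one (both carbinol epimers), via vinyllithium 17 (not isolated), via lithium alkoxide 18 (not isolated)
Conditions: n-BuLi, THF, −78 °C; cannulate into 16 (1.2 equiv), THF, −78 °C; TBSOTf (1.1 equiv), 2,6-lutidine, −78 to −40 °C; Et3N, aq. NaHCO3
Reagents that add atoms: tert-butyldimethylsilyl trifluoromethanesulfonate, CC(C)(C)[Si](C)(C)OS(=O)(=O)C(F)(F)F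
Why: Tin–lithium exchange of an alpha-alkoxy vinylstannane is fast at −78 °C and avoids a strong base that would attack the benzyl ethers; vinyllithium 17 adds once to one of the two equivalent carbonyl groups of the squarate (1,2-addition, inverse addition), and the tertiary alkoxide 18 is silylated in the same flask; the new carbinol centre forms without control and is destroyed in the next step.

Step 10
Reactants: 19 4-{(3S)-3-[2,5-bis(benzyloxy)-3,4-dimethoxyphenyl]-3,4-dihydro-2H-pyran-6-yl}-4-[(tert-butyldimethylsilyl)oxy]-2,3-dimethoxycyclobut-2-en-1-one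
Product: 22 (3S)-3-[2,5-bis(benzyloxy)-3,4-dimethoxyphenyl]-8-[(tert-butyldimethylsilyl)oxy]-6,7-dimethoxychroman-5-ol, via dienylketene 20 (not isolated), via cyclohexadienone 21 (not isolated)
Conditions: degassed toluene (0.02 M), 110–140 °C, sealed base-washed vessel
Reagents that add atoms: none
Why: Heating opens the cyclobutenone by a conrotatory four-electron electrocyclic cleavage of the bond between the carbonyl carbon and the carbinol carbon. Torquoselectivity sends the donor silyloxy group outward, so the dihydropyranyl group turns inward and dienylketene 20 has the enol ether double bond cis to the ketene across the central C=C bond. A six-electron electrocyclisation, which can equally be seen as attack of the nucleophilic enol ether β-carbon on the electrophilic ketene carbon, forms the C4a–C5 bond and closes ring A as cyclohexadienone 21, and enolisation of the C4a–H gives phenol 22. The closest known reaction type is the thermal ring expansion of 4-alkenyl-4-silyloxy- or 4-alkoxycyclobutenones made from squarate esters to monoprotected hydroquinones, which includes adducts of 2-lithiated cyclic enol ethers. Ring A is closed as a six-membered carbocycle in the 6π mode; no lasting stereocentre is created (the carbinol centre is consumed and C4a becomes aromatic) and C3 is remote from every bond that changes. The selectivities needed are outward rotation of the silyloxy group, secured by its donor character, and intramolecular capture of the ketene in preference to dimerisation or hydration, secured by dilution and dry, degassed conditions. The oxygen pattern (C5 hydroxyl from the ketene, C6 and C7 methoxyls, C8 silyloxy para to the free hydroxyl) follows from the connectivity of 19 and cannot scramble.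

Step 11
Reactants: 22 (3S)-3-[2,5-bis(benzyloxy)-3,4-dimethoxyphenyl]-8-[(tert-butyldimethylsilyl)oxy]-6,7-dimethoxychroman-5-ol
Product: 23 (3S)-3-[2,5-bis(benzyloxy)-3,4-dimethoxyphenyl]-8-[(tert-butyldimethylsilyl)oxy]-6,7-dimethoxychroman-5-yl trifluoromethanesulfonate
Conditions: Tf2O, pyridine, CH2Cl2, 0 °C
Reagents that add atoms: trifluoromethanesulfonic anhydride, O=S(=O)(OS(=O)(=O)C(F)(F)F)C(F)(F)F
Why: O-Sulfonylation of the only free phenol with triflic anhydride and pyridine; the aryl silyl ether, benzyl ethers and methyl ethers are inert under these conditions.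

Step 12
Reactants: 23 (3S)-3-[2,5-bis(benzyloxy)-3,4-dimethoxyphenyl]-8-[(tert-butyldimethylsilyl)oxy]-6,7-dimethoxychroman-5-yl trifluoromethanesulfonate
Product: 24 tert-butyl{[(3S)-3-[2,5-bis(benzyloxy)-3,4-dimethoxyphenyl]-6,7-dimethoxychroman-8-yl]oxy}dimethylsilane
Conditions: Pd(OAc)2 (10 mol %), dppf (12 mol %), HCO2H, Et3N, DMF, 80 °C
Reagents that add atoms: none
Why: Palladium-catalysed reduction of an aryl triflate by formate: zerovalent palladium formed in situ from Pd(OAc)2 and the bisphosphine inserts into the C–O bond, formate exchanges for triflate and loses CO2 to give an aryl palladium hydride, and reductive elimination leaves hydrogen at C5; the wide-bite-angle ligand is the usual choice for hindered electron-rich triflates, and any loss of the silyl group here is harmless because the next step removes it.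

Step 13
Reactants: 24 tert-butyl{[(3S)-3-[2,5-bis(benzyloxy)-3,4-dimethoxyphenyl]-6,7-dimethoxychroman-8-yl]oxy}dimethylsilane
Product: 25 (3S)-3-[2,5-bis(benzyloxy)-3,4-dimethoxyphenyl]-6,7-dimethoxychroman-8-ol
Conditions: Bu4NF, AcOH, THF, 0 °C
Reagents that add atoms: none
Why: Fluoride cleaves the aryl silyl ether at 0 °C; acetic acid protonates the electron-rich phenoxide as it forms, which protects it from air oxidation; benzyl and methyl ethers are untouched.

Step 14
Reactants: 25 (3S)-3-[2,5-bis(benzyloxy)-3,4-dimethoxyphenyl]-6,7-dimethoxychroman-8-ol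
Product: 27 5-[(3S)-8-hydroxy-6,7-dimethoxychroman-3-yl]-2,3-dimethoxycyclohexa-2,5-diene-1,4-dione, via hydroquinone 26 (not isolated)
Conditions: H2 (1 atm), Pd/C, EtOAc, rt; filter under Ar; then Ag2O (1.1 equiv), Na2SO4, EtOAc, 0 °C
Reagents that add atoms: none
Why: Hydrogenolysis over Pd/C removes both benzyl ethers to give hydroquinone 26, which is oxidised at once by a slight excess of Ag2O, a neutral two-electron oxidant that takes a tetraoxygenated hydroquinone to the quinone far faster than it attacks a monophenol; no base is present, so the C3 stereocentre next to the new quinone cannot epimerise by enolisation.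

## Compound list

1 | 2,3-dimethoxy-1,4-benzoquinone | COC1=C(OC)C(=O)C=CC1=O | starting material
2 | 2,3-dimethoxybenzene-1,4-diol | COc1c(O)ccc(O)c1OC | intermediate (not isolated)
3 | 1,4-bis(benzyloxy)-2,3-dimethoxybenzene | COc1c(OCc2ccccc2)ccc(OCc2ccccc2)c1OC | intermediate
4 | 1,4-bis(benzyloxy)-5-bromo-2,3-dimethoxybenzene | COc1c(OCc2ccccc2)cc(Br)c(OCc2ccccc2)c1OC | intermediate
5 | [2,5-bis(benzyloxy)-3,4-dimethoxyphenyl]lithium | [Li]c1cc(OCc2ccccc2)c(OC)c(OC)c1OCc1ccccc1 | intermediate (not isolated)
6 | [2,5-bis(benzyloxy)-3,4-dimethoxyphenyl]boronic acid | OB(O)c1cc(OCc2ccccc2)c(OC)c(OC)c1OCc1ccccc1 | intermediate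
7 | furan-2(5H)-one | O=C1OCC=C1 | starting material
8 | (4S)-4-[2,5-bis(benzyloxy)-3,4-dimethoxyphenyl]dihydrofuran-2(3H)-one | O=C1C[C@@H](c2cc(OCc3ccccc3)c(OC)c(OC)c2OCc2ccccc2)CO1 | intermediate
9 | (4S)-4-[2,5-bis(benzyloxy)-3,4-dimethoxyphenyl]tetrahydrofuran-2-ol (both anomers) | OC1C[C@@H](c2cc(OCc3ccccc3)c(OC)c(OC)c2OCc2ccccc2)CO1 | intermediate
10 | (2S)-2-[2,5-bis(benzyloxy)-3,4-dimethoxyphenyl]-5-methoxypent-4-en-1-ol (E and Z) | COC=CC[C@@H](c1cc(OCc2ccccc2)c(OC)c(OC)c1OCc1ccccc1)CO | intermediate
11 | (5S)-5-[2,5-bis(benzyloxy)-3,4-dimethoxyphenyl]-2-methoxytetrahydro-2H-pyran (both C2 epimers) | COC1CC[C@@H](c2cc(OCc3ccccc3)c(OC)c(OC)c2OCc2ccccc2)CO1 | intermediate (not isolated)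
12 | (5S)-5-[2,5-bis(benzyloxy)-3,4-dimethoxyphenyl]-2-(phenylsulfonyl)tetrahydro-2H-pyran (both C2 epimers) | O=S(=O)(c1ccccc1)C1CC[C@@H](c2cc(OCc3ccccc3)c(OC)c(OC)c2OCc2ccccc2)CO1 | intermediate
13 | [(5S)-5-[2,5-bis(benzyloxy)-3,4-dimethoxyphenyl]-2-(phenylsulfonyl)tetrahydro-2H-pyran-2-yl]lithium | [Li]C1(S(=O)(=O)c2ccccc2)CC[C@@H](c2cc(OCc3ccccc3)c(OC)c(OC)c2OCc2ccccc2)CO1 | intermediate (not isolated)
14 | tributyl[(5S)-5-[2,5-bis(benzyloxy)-3,4-dimethoxyphenyl]-2-(phenylsulfonyl)tetrahydro-2H-pyran-2-yl]stannane | CCCC[Sn](CCCC)(CCCC)C1(S(=O)(=O)c2ccccc2)CC[C@@H](c2cc(OCc3ccccc3)c(OC)c(OC)c2OCc2ccccc2)CO1 | intermediate (not isolated)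
15 | tributyl{(3S)-3-[2,5-bis(benzyloxy)-3,4-dimethoxyphenyl]-3,4-dihydro-2H-pyran-6-yl}stannane | CCCC[Sn](CCCC)(CCCC)C1=CC[C@@H](c2cc(OCc3ccccc3)c(OC)c(OC)c2OCc2ccccc2)CO1 | intermediate
16 | dimethyl squarate (3,4-dimethoxycyclobut-3-ene-1,2-dione) | COC1=C(OC)C(=O)C1=O | starting material
17 | {(3S)-3-[2,5-bis(benzyloxy)-3,4-dimethoxyphenyl]-3,4-dihydro-2H-pyran-6-yl}lithium | [Li]C1=CC[C@@H](c2cc(OCc3ccccc3)c(OC)c(OC)c2OCc2ccccc2)CO1 | intermediate (not isolated)
18 | lithium 1-{(3S)-3-[2,5-bis(benzyloxy)-3,4-dimethoxyphenyl]-3,4-dihydro-2H-pyran-6-yl}-2,3-dimethoxy-4-oxocyclobut-2-en-1-olate | COC1=C(OC)C(O[Li])(C2=CC[C@@H](c3cc(OCc4ccccc4)c(OC)c(OC)c3OCc3ccccc3)CO2)C1=O | intermediate (not isolated)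
19 | 4-{(3S)-3-[2,5-bis(benzyloxy)-3,4-dimethoxyphenyl]-3,4-dihydro-2H-pyran-6-yl}-4-[(tert-butyldimethylsilyl)oxy]-2,3-dimethoxycyclobut-2-en-1-one (both carbinol epimers) | COC1=C(OC)C(O[Si](C)(C)C(C)(C)C)(C2=CC[C@@H](c3cc(OCc4ccccc4)c(OC)c(OC)c3OCc3ccccc3)CO2)C1=O | intermediate
20 | (3Z)-4-{(3S)-3-[2,5-bis(benzyloxy)-3,4-dimethoxyphenyl]-3,4-dihydro-2H-pyran-6-yl}-4-[(tert-butyldimethylsilyl)oxy]-2,3-dimethoxybuta-1,3-dien-1-one | O=C=C(OC)/C(OC)=C(/O[Si](C)(C)C(C)(C)C)C1=CC[C@@H](c2cc(OCc3ccccc3)c(OC)c(OC)c2OCc2ccccc2)CO1 | intermediate (not isolated)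
21 | (3S)-3-[2,5-bis(benzyloxy)-3,4-dimethoxyphenyl]-8-[(tert-butyldimethylsilyl)oxy]-6,7-dimethoxy-2,3,4,4a-tetrahydro-5H-chromen-5-one (both C4a epimers) | O=C1C(OC)=C(OC)C(O[Si](C)(C)C(C)(C)C)=C2OC[C@H](c3cc(OCc4ccccc4)c(OC)c(OC)c3OCc3ccccc3)CC12 | intermediate (not isolated)
22 | (3S)-3-[2,5-bis(benzyloxy)-3,4-dimethoxyphenyl]-8-[(tert-butyldimethylsilyl)oxy]-6,7-dimethoxychroman-5-ol | COc1c(O)c2c(c(O[Si](C)(C)C(C)(C)C)c1OC)OC[C@H](c1cc(OCc3ccccc3)c(OC)c(OC)c1OCc1ccccc1)C2 | intermediate
23 | (3S)-3-[2,5-bis(benzyloxy)-3,4-dimethoxyphenyl]-8-[(tert-butyldimethylsilyl)oxy]-6,7-dimethoxychroman-5-yl trifluoromethanesulfonate | COc1c(OS(=O)(=O)C(F)(F)F)c2c(c(O[Si](C)(C)C(C)(C)C)c1OC)OC[C@H](c1cc(OCc3ccccc3)c(OC)c(OC)c1OCc1ccccc1)C2 | intermediate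
24 | tert-butyl{[(3S)-3-[2,5-bis(benzyloxy)-3,4-dimethoxyphenyl]-6,7-dimethoxychroman-8-yl]oxy}dimethylsilane | COc1cc2c(c(O[Si](C)(C)C(C)(C)C)c1OC)OC[C@H](c1cc(OCc3ccccc3)c(OC)c(OC)c1OCc1ccccc1)C2 | intermediate
25 | (3S)-3-[2,5-bis(benzyloxy)-3,4-dimethoxyphenyl]-6,7-dimethoxychroman-8-ol | COc1cc2c(c(O)c1OC)OC[C@H](c1cc(OCc3ccccc3)c(OC)c(OC)c1OCc1ccccc1)C2 | intermediate
26 | (3S)-3-(2,5-dihydroxy-3,4-dimethoxyphenyl)-6,7-dimethoxychroman-8-ol | COc1cc2c(c(O)c1OC)OC[C@H](c1cc(O)c(OC)c(OC)c1O)C2 | intermediate (not isolated)
27 | 5-[(3S)-8-hydroxy-6,7-dimethoxychroman-3-yl]-2,3-dimethoxycyclohexa-2,5-diene-1,4-dione (CNP0269725.1) | COC1=C(OC)C(=O)C([C@H]2COc3c(cc(OC)c(OC)c3O)C2)=CC1=O | target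

## Step count and least certain steps

Total: 14 steps. Longest linear sequence: 14 steps, from 1 to 27 (7 and 16 are bought and enter directly).

**Step 10 (key step).** The likely failure is a 6π closure that is too slow. Dienylketene 20 is fully substituted and the bulky silyloxy group sits between the pyran oxygen and a methoxy group, so ring opening may revert faster than ring A closes. Prolonged heating then invites loss of the silyl group, ketene dimerisation or capture by traces of water. The fallback sets out from stannane 15 and returns at 25. Alkoxide 18 is trapped with chloromethyl methyl ether instead of the silyl triflate, giving the methoxymethyl-protected cyclobutenone F1, which carries a smaller, thermally inert donor. Thermolysis should give the 8-(methoxymethoxy) phenol F2. Triflation gives triflate F3 and formate reduction gives the 8-(methoxymethoxy)chroman F4. Dilute HCl in methanol then removes the acetal to give 25.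

**Step 4.** The likely failure is protodeboronation of the electron-rich, ortho-alkoxy boronic acid outrunning insertion of the weakly binding furanone, with loss of enantioselectivity if the temperature has to be raised. The fallback sets out from 6 and returns at 8. Suzuki coupling of 6 with commercial 4-bromofuran-2(5H)-one (Pd(PPh3)4, KF, THF/H2O) gives the achiral butenolide 4-[2,5-bis(benzyloxy)-3,4-dimethoxyphenyl]furan-2(5H)-one F5. Asymmetric conjugate reduction with a copper hydride (Cu(OAc)2, p-tol-BINAP, polymethylhydrosiloxane, t-BuOH) then sets the stereocentre. The ligand antipode is chosen to deliver hydride to the face that gives (4S)-lactone 8.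

**Step 8.** The likely failure is decomposition of the lithiated sulfone 13 before it meets the tin chloride (loss of sulfinate, or competing deprotonation of the benzylic OCH2 groups), or incomplete elimination from 14. The fallback sets out from 10 and returns at 17.
- Mild aqueous acid hydrolyses 10 to the six-membered lactol F6.
- TEMPO with PhI(OAc)2 oxidises it to the δ-lactone F7.
- KN(SiMe3)2 and diphenyl chlorophosphate give the ketene acetal phosphate F8.
- Pd(PPh3)4, Me3SnSnMe3 and LiCl give the trimethylstannane F9.
- MeLi at −78 °C gives vinyllithium 17.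

**Step 12.** The likely failure is slow oxidative addition into the C–O bond of an electron-rich triflate flanked by the C4 methylene and the C6 methoxy group, so that S–O cleavage back to phenol 22 competes. The fallback sets out from 22 and returns at 26. Phenol 22 is converted with 5-chloro-1-phenyl-1H-tetrazole and K2CO3 in acetone into the tetrazolyl ether F10. Bu4NF with AcOH removes the silyl group to give the tetrazolyl ether phenol F11. Hydrogenolysis over Pd/C then cleaves the C5–O bond together with both benzyl ethers and gives hydroquinone 26, which is oxidised as in step 14.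

**Step 14.** The likely failure is over-oxidation. The freed C8 phenol is a 2,6-dioxygenated phenol with an open para position (C5) and is prone to oxidative coupling if oxidant remains after the hydroquinone is consumed. The fallback sets out from 24 and returns at 27, reversing the order of unmasking. Hydrogenolysis of 24 gives the silyl-protected hydroquinone F12, Ag2O oxidises it to the silyl-protected quinone F13 with ring A fully capped, and Bu4NF buffered with excess AcOH in THF at 0 °C then frees the C8 hydroxyl.

## Further compounds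

F1 | step 10 | 4-{(3S)-3-[2,5-bis(benzyloxy)-3,4-dimethoxyphenyl]-3,4-dihydro-2H-pyran-6-yl}-2,3-dimethoxy-4-(methoxymethoxy)cyclobut-2-en-1-one | COCOC1(C2=CC[C@@H](c3cc(OCc4ccccc4)c(OC)c(OC)c3OCc3ccccc3)CO2)C(OC)=C(OC)C1=O
F2 | step 10 | (3S)-3-[2,5-bis(benzyloxy)-3,4-dimethoxyphenyl]-6,7-dimethoxy-8-(methoxymethoxy)chroman-5-ol | COCOc1c(OC)c(OC)c(O)c2c1OC[C@H](c1cc(OCc3ccccc3)c(OC)c(OC)c1OCc1ccccc1)C2
F3 | step 10 | (3S)-3-[2,5-bis(benzyloxy)-3,4-dimethoxyphenyl]-6,7-dimethoxy-8-(methoxymethoxy)chroman-5-yl trifluoromethanesulfonate | COCOc1c(OC)c(OC)c(OS(=O)(=O)C(F)(F)F)c2c1OC[C@H](c1cc(OCc3ccccc3)c(OC)c(OC)c1OCc1ccccc1)C2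
F4 | step 10 | (3S)-3-[2,5-bis(benzyloxy)-3,4-dimethoxyphenyl]-6,7-dimethoxy-8-(methoxymethoxy)chroman | COCOc1c(OC)c(OC)cc2c1OC[C@H](c1cc(OCc3ccccc3)c(OC)c(OC)c1OCc1ccccc1)C2
F5 | step 4 | 4-[2,5-bis(benzyloxy)-3,4-dimethoxyphenyl]furan-2(5H)-one | O=C1C=C(c2cc(OCc3ccccc3)c(OC)c(OC)c2OCc2ccccc2)CO1
F6 | step 8 | (5S)-5-[2,5-bis(benzyloxy)-3,4-dimethoxyphenyl]tetrahydro-2H-pyran-2-ol | OC1CC[C@@H](c2cc(OCc3ccccc3)c(OC)c(OC)c2OCc2ccccc2)CO1
F7 | step 8 | (5S)-5-[2,5-bis(benzyloxy)-3,4-dimethoxyphenyl]tetrahydro-2H-pyran-2-one | O=C1CC[C@@H](c2cc(OCc3ccccc3)c(OC)c(OC)c2OCc2ccccc2)CO1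
F8 | step 8 | (3S)-3-[2,5-bis(benzyloxy)-3,4-dimethoxyphenyl]-3,4-dihydro-2H-pyran-6-yl diphenyl phosphate | O=P(Oc1ccccc1)(Oc1ccccc1)OC1=CC[C@@H](c2cc(OCc3ccccc3)c(OC)c(OC)c2OCc2ccccc2)CO1
F9 | step 8 | trimethyl{(3S)-3-[2,5-bis(benzyloxy)-3,4-dimethoxyphenyl]-3,4-dihydro-2H-pyran-6-yl}stannane | C[Sn](C)(C)C1=CC[C@@H](c2cc(OCc3ccccc3)c(OC)c(OC)c2OCc2ccccc2)CO1
F10 | step 12 | 5-{[(3S)-3-[2,5-bis(benzyloxy)-3,4-dimethoxyphenyl]-8-[(tert-butyldimethylsilyl)oxy]-6,7-dimethoxychroman-5-yl]oxy}-1-phenyl-1H-tetrazole | COc1c(Oc3nnnn3-c3ccccc3)c2c(c(O[Si](C)(C)C(C)(C)C)c1OC)OC[C@H](c1cc(OCc3ccccc3)c(OC)c(OC)c1OCc1ccccc1)C2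
F11 | step 12 | (3S)-3-[2,5-bis(benzyloxy)-3,4-dimethoxyphenyl]-6,7-dimethoxy-5-[(1-phenyl-1H-tetrazol-5-yl)oxy]chroman-8-ol | COc1c(Oc3nnnn3-c3ccccc3)c2c(c(O)c1OC)OC[C@H](c1cc(OCc3ccccc3)c(OC)c(OC)c1OCc1ccccc1)C2
F12 | step 14 | 2-[(3S)-8-[(tert-butyldimethylsilyl)oxy]-6,7-dimethoxychroman-3-yl]-5,6-dimethoxybenzene-1,4-diol | COc1cc2c(c(O[Si](C)(C)C(C)(C)C)c1OC)OC[C@H](c1cc(O)c(OC)c(OC)c1O)C2
F13 | step 14 | 5-[(3S)-8-[(tert-butyldimethylsilyl)oxy]-6,7-dimethoxychroman-3-yl]-2,3-dimethoxycyclohexa-2,5-diene-1,4-dione | COC1=C(OC)C(=O)C([C@H]2COc3c(cc(OC)c(OC)c3O[Si](C)(C)C(C)(C)C)C2)=CC1=O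
A1 | alternative 1 | 8-(benzyloxy)-6,7-dimethoxy-2H-chromene | COc1cc2c(OCC=C2)c(OCc2ccccc2)c1OC
A2 | alternative 1 | cis-4-(benzyloxy)-2,3,9,10-tetramethoxy-6a,11a-dihydro-6H-benzofuro[3,2-c]chromen-8-ol (cis-fused pterocarpan, configured as in the SMILES) | COc1c(OC)c(O)cc2c1O[C@@H]1c3cc(OC)c(OC)c(OCc4ccccc4)c3OC[C@H]21
A3 | alternative 2 | 4,4,5,5-tetramethyl-2-vinyl-1,3,2-dioxaborolane | C=CB1OC(C)(C)C(C)(C)O1
A4 | alternative 2 | [2-(benzyloxy)-6-bromo-3,4-dimethoxyphenoxy](tert-butyl)dimethylsilane | Brc1cc(OC)c(OC)c(OCc2ccccc2)c1O[Si](C)(C)C(C)(C)C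
A5 | alternative 2 | 2-{(1S)-1-[2,5-bis(benzyloxy)-3,4-dimethoxyphenyl]-2-[3-(benzyloxy)-2-[(tert-butyldimethylsilyl)oxy]-4,5-dimethoxyphenyl]ethyl}-4,4,5,5-tetramethyl-1,3,2-dioxaborolane | CC1(C)OB(OC1(C)C)[C@@H](Cc1cc(OC)c(OC)c(OCc2ccccc2)c1O[Si](C)(C)C(C)(C)C)c1cc(OCc2ccccc2)c(OC)c(OC)c1OCc1ccccc1
A6 | alternative 3 | (3S)-3-ethynyl-6,7-dimethoxy-8-(methoxymethoxy)chroman | C#C[C@H]1COc2c(cc(OC)c(OC)c2OCOC)C1
A7 | alternative 3 | 4-{[(3S)-6,7-dimethoxy-8-(methoxymethoxy)chroman-3-yl]ethynyl}-4-hydroxy-2,3-dimethoxycyclobut-2-en-1-one | COC1=C(OC)C(O)(C#C[C@H]2COc3c(cc(OC)c(OC)c3OCOC)C2)C1=O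
A8 | alternative 3 | 5-[(3S)-6,7-dimethoxy-8-(methoxymethoxy)chroman-3-yl]-2,3-dimethoxycyclohexa-2,5-diene-1,4-dione | COC1=C(OC)C(=O)C([C@H]2COc3c(cc(OC)c(OC)c3OCOC)C2)=CC1=O
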